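## The problem

The target **16** is a 1,5-epoxy diarylheptanoid built on a single oxane ring (O1, C2–C6). C2 carries a 2-(4-hydroxy-3-methoxyphenyl)ethyl group, C4 an acetoxy group and C6 a 3,4-dihydroxy-5-methoxyphenyl group, and all three ring stereocentres are S. In the chair this means the C2 and C6 substituents are cis and both equatorial, while the C4 acetate lies on the opposite face and is axial. Only one element of absolute configuration has to come from outside. Once C6 is fixed, C2 can follow by the thermodynamic preference for the diequatorial 2,6-cis ring, and the locked chair then decides the face on which a C4 ketone is reduced. The axial C4–O bond is the less stable one and must be made under kinetic control. The sensitive groups all belong to the final product: the catechol oxidises easily, the C6–O1 bond becomes a para-hydroxybenzylic ether that can ionise through a quinone methide, and the secondary acetate will not survive basic or fluoride deprotection next to free phenols. The phenols therefore have to travel in a form that is removed under neutral conditions after the acetate is in place. What makes a short synthesis possible is the 1,3,5-oxygen pattern of the ring: C3–C4–C5 with the C4 oxygen is an acetoacetate unit, and C2 and C6 are aldehyde carbons joined through O1, the carbonyl oxygen of one of them.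

## Retrosynthesis

**16 ⇒ 15.** The three phenolic O–H bonds are traced back to benzyl ethers. Benzyl is preferred to silyl or acetal protection because it survives strong protic acid, heating in wet solvent and a trialkylborohydride. It is also released by hydrogenolysis in a neutral medium that leaves the acetate and the new catechol alone. The forward reaction must cleave three aryl benzyl ethers without touching the benzylic C6–O1 bond of the ring.

**15 ⇒ 14 ⇒ 13.** The acetyl C–O bond and then the C4–H bond are removed, which leads to the 2,6-cis oxan-4-one **13**. This takes away the one stereocentre that cannot be set by equilibration and leaves a ketone in a conformationally locked ring. A Prins-type construction of the ring would deliver the equatorial C4 oxygen and would need a later inversion. The forward reduction must instead deliver hydride from the equatorial direction to give the axial alcohol **14**.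

**13 ⇒ 12.** A methoxycarbonyl group is added back at C3. This adds no stereochemical burden, since the β-keto ester is largely enolised, and it supplies the doubly activated carbon that the ring assembly needs. The forward step is a decarboxylation that must leave the 2,6-cis relationship intact.

**12 ⇒ 2 + 8 + 5 (key disconnection).** Three bonds are cut at once: C5–C6, C2–C3 and O1–C2. C6 with O1 returns to the aryl aldehyde **2**, C2 to the 3-arylpropanal **5**, and C3–C5 with the ester to the bis-silyl dienolate **8** of methyl acetoacetate.

- Against a linear chain synthesis followed by etherification, this cut is better because no acyclic stereo-triad has to be prepared.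
- Against a hetero-Diels–Alder route followed by conjugate addition, it is better because the thermodynamic 2,6-cis isomer is the natural outcome.
- The precursors are three achiral compounds of seven to seventeen heavy atoms, against a product with one ring and two stereocentres.
- The forward reaction needs a catalyst-controlled vinylogous aldol addition to **2**, regioselective condensation with **5**, and a reversible ring closure that places the arylethyl group equatorial.

**2 ⇐ 1; 5 ⇐ 4 ⇐ 3; 8 ⇐ 7 ⇐ 6.** The fragments come from catalogue compounds by functional-group changes only.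

- Aldehyde **2** comes from 3,4-dihydroxy-5-methoxybenzaldehyde **1** by double O-benzylation.
- Aldehyde **5** comes from 4-(3-hydroxypropyl)-2-methoxyphenol **3** by phenol-selective benzylation to **4** and oxidation. Starting from the alcohol avoids a reduce-and-reoxidise detour from the corresponding acid.
- Dienolate **8** comes from methyl acetoacetate **6** by two successive silylations through **7**. It is made fresh because its quality governs the catalytic aldol step.

## Roads not taken

**Alternative 1:** The chain is cut at C3–C4 and C4–C5, with C4 masked as a dithiane. In the forward direction, lithiated 2-(tert-butyldimethylsilyl)-1,3-dithiane **A4** would open the enantiopure epoxide (2S)-2-{2-[4-(benzyloxy)-3-methoxyphenyl]ethyl}oxirane **A2** at its terminal carbon. A solvent-triggered 1,4-Brook rearrangement would regenerate the carbanion, which would then open the racemic aryl oxirane **A3** to give the full chain **A1** as both C6 epimers. Acid-mediated closure of O1–C6 through the benzylic cation and unmasking of the dithiane would reach ketone **13**.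

- Merits: the absolute configuration at C2 comes from a resolved epoxide and not from a catalytic aldol step, C6 needs no control because the cyclisation is stereoconvergent, and the whole carbon chain is made in one flask.
- Weak points: an electron-rich aryl oxirane invites attack at the benzylic carbon and rearrangement, and the second alkylation uses a hindered carbanion. The dithiane must later be removed by oxidative or thiophilic-metal reagents in the presence of three electron-rich arenes.
- Step economy: two separate epoxide syntheses, the cyclisation and the unmasking make the route some two to three steps longer before it even reaches **13**.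
- Comparison: this road is the better one in certainty of enantiopurity. The chosen plan sets against it a ring-forming step that also installs the C4 carbonyl directly, with no sulfur to remove.

**Alternative 2:** The ring is cut at O1–C2, and the C2–C7 bond of the side chain is formed as an alkene. Cross-metathesis of the alkenol **A6**, the mono-silyl ether of a syn-1,3-diol, with the aryl vinyl ketone **A7** over a second-generation Hoveyda–Grubbs catalyst would give an enone. The C6 hydroxyl would add to it in situ and close the 2,6-cis oxane **A5**, which already carries the axial C4 silyl ether.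

- Merits: C4 is set in the acyclic precursor, so there is no late hydride-facial question. The closure is neutral and under thermodynamic control.
- Weak points: **A5** has a ketone at C8 that the target lacks. Removing it by hydrogenolysis of the derived benzylic alcohol would compete with the C6–O1 bond, which is the same kind of bond. Removing it by basic hydrazone reduction invites retro-oxa-Michael opening of the β-alkoxy ketone.
- Step economy: **A6** needs two separately controlled stereocentres and a differentiated diol, and the silyl group must later be exchanged for acetyl.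
- Comparison: this road is better in that it avoids the reduction and decarboxylation steps. The chosen plan has the correct oxidation level at every chain carbon from the outset and needs only one externally controlled stereocentre.

**Alternative 3:** The ring is cut at O1–C6. Constant-current anodic oxidation of the phenolic syn-diol **A9** would convert the free 4-alkylphenol into a para-quinone methide. The C2 hydroxyl would add to its exocyclic carbon to give the oxanol **A8** with the aryl group equatorial; attack by the C4 hydroxyl would need a four-membered ring and should not compete.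

- Merits: the most fragile bond is made last, from the innate reactivity of the phenol. No ketone is reduced, and both carbinol centres come from 1,3-diol chemistry.
- Weak points: the substrate contains two further electron-rich arenes and benzyl ethers that can also be oxidised, and **A8** is itself an oxidisable phenol. The catechol of **1** would have to be mono-benzylated regioselectively. The free phenol of **A8** would acylate before the C4 hydroxyl, so acetylation needs extra protecting-group steps.
- Step economy: **A9** requires an enantio- and diastereoselective chain synthesis of its own.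
- Comparison: this road has the more direct ring closure and the shorter sequence after it. The chosen plan relies on a ring-forming reaction class with established scope and assembles ring and chain together from three simple components.

Key step: step 6

Assumption: the Ti(OiPr)4–BINOL catalyst is taken to show its usual facial sense with aryl aldehydes ((R)-ligand giving the (R)-carbinol), so (S)-BINOL is specified for the (S)-configured C6. If the sense proves opposite, the antipodal ligand is used with no other change.

## Route

Step 1
Reactants: 1 3,4-dihydroxy-5-methoxybenzaldehyde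
Product: 2 3,4-bis(benzyloxy)-5-methoxybenzaldehyde
Conditions: BnBr, K2CO3, DMF, 60 °C
Reagents that add atoms: benzyl bromide, BrCc1ccccc1
Why: Williamson etherification of both phenoxides; the aldehyde is inert to carbonate and the product has no acidic site left.

Step 2
Reactants: 3 4-(3-hydroxypropyl)-2-methoxyphenol
Product: 4 3-[4-(benzyloxy)-3-methoxyphenyl]propan-1-ol
Conditions: BnBr, K2CO3, acetone, reflux
Reagents that add atoms: benzyl bromide, BrCc1ccccc1
Why: Williamson etherification; K2CO3 deprotonates only the phenol, so the primary alcohol stays free.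

Step 3
Reactants: 4 3-[4-(benzyloxy)-3-methoxyphenyl]propan-1-ol
Product: 5 3-[4-(benzyloxy)-3-methoxyphenyl]propanal
Conditions: Dess–Martin periodinane, CH2Cl2, 0 °C to rt
Reagents that add atoms: none
Why: Dess–Martin oxidation of a primary alcohol stops at the aldehyde under neutral, anhydrous conditions; the aldehyde is used promptly to avoid self-aldol condensation.

Step 4
Reactants: 6 methyl acetoacetate
Product: 7 methyl 3-(trimethylsilyloxy)but-2-enoate (E/Z mixture, geometry immaterial)
Conditions: Me3SiCl, Et3N, hexane, rt
Reagents that add atoms: chlorotrimethylsilane, C[Si](C)(C)Cl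
Why: O-silylation of the enol of a β-keto ester; the ammonium salt precipitates from hexane and is filtered off.

Step 5
Reactants: 7 methyl 3-(trimethylsilyloxy)but-2-enoate
Product: 8 1-methoxy-1,3-bis(trimethylsilyloxy)buta-1,3-diene
Conditions: LiN(i-Pr)2, THF, −78 °C; then Me3SiCl, −78 °C to rt
Reagents that add atoms: chlorotrimethylsilane, C[Si](C)(C)Cl
Why: γ-Deprotonation of the vinylogous ester and O-silylation of the resulting ester dienolate give the bis-silyl dienolate; it is distilled and used fresh because it is moisture-sensitive.

Step 6
Reactants: 2 3,4-bis(benzyloxy)-5-methoxybenzaldehyde; 8 1-methoxy-1,3-bis(trimethylsilyloxy)buta-1,3-diene; 5 3-[4-(benzyloxy)-3-methoxyphenyl]propanal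
Product: 12 methyl (2S,6S)-6-[3,4-bis(benzyloxy)-5-methoxyphenyl]-2-{2-[4-(benzyloxy)-3-methoxyphenyl]ethyl}-4-hydroxy-5,6-dihydro-2H-pyran-3-carboxylate (enol tautomer of the 4-oxooxane-3-carboxylate), via silylated aldol adduct 9 (not isolated), via hydroxy keto ester 10 (not isolated), via Knoevenagel alkylidene 11 (not isolated)
Conditions: Ti(OiPr)4 (cat.), (S)-BINOL (cat.), LiCl (cat.), THF, rt; then CF3CO2H, −78 °C; then 5, THF/CH2Cl2, −78 °C to rt
Reagents that add atoms: none
Why: Asymmetric one-pot Maitland–Japp reaction, a known three-component route to 4-oxooxane-3-carboxylates. The titanium BINOLate formed from Ti(OiPr)4 and (S)-BINOL activates aldehyde 2, and the terminal carbon of dienolate 8 adds in a vinylogous Mukaiyama aldol reaction (C5–C6) to give silylated adduct 9; the ligand alone fixes C6 as S. CF3CO2H cleaves the silyl groups to hydroxy keto ester 10, whose doubly activated methylene condenses with aldehyde 5 in a Knoevenagel reaction (C2–C3) to alkylidene 11. The C6 hydroxyl then closes the oxane by 6-endo-trig oxa-Michael addition (O1–C2). Because this addition is reversible in acid, C2 is set under thermodynamic control relayed from C6, the arylethyl group taking the equatorial position cis to the aryl group. The step needs 2 to be consumed before 5 is added, which the order of addition secures, and it needs condensation at the ester-bearing carbon and not at C5, which the higher acidity of the 1,3-dicarbonyl position secures. It also needs the benzylic carbinol to survive CF3CO2H; the 4-benzyloxy group is twisted out of conjugation by its two ortho neighbours, so this aryl group stabilises a benzylic cation far less than a simple 4-alkoxyphenyl group would. The product should be an enol/keto mixture and is drawn as the enol.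

Step 7
Reactants: 12 methyl (2S,6S)-6-[3,4-bis(benzyloxy)-5-methoxyphenyl]-2-{2-[4-(benzyloxy)-3-methoxyphenyl]ethyl}-4-hydroxy-5,6-dihydro-2H-pyran-3-carboxylate
Product: 13 (2S,6S)-2-[3,4-bis(benzyloxy)-5-methoxyphenyl]-6-{2-[4-(benzyloxy)-3-methoxyphenyl]ethyl}oxan-4-one
Conditions: DMF–H2O, 160 °C (microwave, sealed vessel)
Reagents that add atoms: none
Why: Thermal hydrolysis and decarboxylation of a β-keto ester, CO2 leaving the β-keto acid through a six-membered transition state. Any keto, enol or 2,6-trans material converges on the diequatorial cis ketone, because reversible oxa-Michael opening at O1–C2 leaves C6 untouched and re-closure is directed by it.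

Step 8
Reactants: 13 (2S,6S)-2-[3,4-bis(benzyloxy)-5-methoxyphenyl]-6-{2-[4-(benzyloxy)-3-methoxyphenyl]ethyl}oxan-4-one
Product: 14 (2S,4S,6S)-2-[3,4-bis(benzyloxy)-5-methoxyphenyl]-6-{2-[4-(benzyloxy)-3-methoxyphenyl]ethyl}oxan-4-ol
Conditions: LiBH(s-Bu)3, THF, −78 °C; then H2O
Reagents that add atoms: none
Why: Ketone reduction by a bulky trialkylborohydride; the two equatorial substituents lock the chair, the reagent attacks along the less hindered equatorial trajectory, and the hydroxyl ends up axial (4S), trans to both ring substituents.

Step 9
Reactants: 14 (2S,4S,6S)-2-[3,4-bis(benzyloxy)-5-methoxyphenyl]-6-{2-[4-(benzyloxy)-3-methoxyphenyl]ethyl}oxan-4-ol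
Product: 15 (2S,4S,6S)-2-[3,4-bis(benzyloxy)-5-methoxyphenyl]-6-{2-[4-(benzyloxy)-3-methoxyphenyl]ethyl}oxan-4-yl acetate
Conditions: Ac2O, pyridine, DMAP (cat.), CH2Cl2, rt
Reagents that add atoms: acetic anhydride, CC(=O)OC(C)=O
Why: DMAP-catalysed acylation of a secondary alcohol with retention at C4; no other nucleophilic group is present because all phenols are benzylated.

Step 10
Reactants: 15 (2S,4S,6S)-2-[3,4-bis(benzyloxy)-5-methoxyphenyl]-6-{2-[4-(benzyloxy)-3-methoxyphenyl]ethyl}oxan-4-yl acetate
Product: 16 (2S,4S,6S)-2-(3,4-dihydroxy-5-methoxyphenyl)-6-[2-(4-hydroxy-3-methoxyphenyl)ethyl]oxan-4-yl acetate (CNP0143286.2)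
Conditions: H2 (1 atm), 10% Pd/C, EtOAc, rt
Reagents that add atoms: none
Why: Catalytic hydrogenolysis of aryl benzyl ethers in a neutral medium; these cleave much faster than the dialkyl benzylic C6–O1 bond, and the acetate and the catechol are stable in neutral ethyl acetate under hydrogen.

## Compound list

1 | 3,4-dihydroxy-5-methoxybenzaldehyde | COc1cc(C=O)cc(O)c1O | starting material
2 | 3,4-bis(benzyloxy)-5-methoxybenzaldehyde | COc1cc(C=O)cc(OCc2ccccc2)c1OCc1ccccc1 | intermediate
3 | 4-(3-hydroxypropyl)-2-methoxyphenol | COc1cc(CCCO)ccc1O | starting material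
4 | 3-[4-(benzyloxy)-3-methoxyphenyl]propan-1-ol | COc1cc(CCCO)ccc1OCc1ccccc1 | intermediate
5 | 3-[4-(benzyloxy)-3-methoxyphenyl]propanal | COc1cc(CCC=O)ccc1OCc1ccccc1 | intermediate
6 | methyl acetoacetate | COC(=O)CC(C)=O | starting material
7 | methyl 3-(trimethylsilyloxy)but-2-enoate (E/Z mixture) | COC(=O)C=C(C)O[Si](C)(C)C | intermediate
8 | 1-methoxy-1,3-bis(trimethylsilyloxy)buta-1,3-diene | COC(O[Si](C)(C)C)=CC(=C)O[Si](C)(C)C | intermediate
9 | methyl (5S)-5-[3,4-bis(benzyloxy)-5-methoxyphenyl]-3,5-bis(trimethylsilyloxy)pent-2-enoate | COC(=O)C=C(O[Si](C)(C)C)C[C@H](O[Si](C)(C)C)c1cc(OCc2ccccc2)c(OCc2ccccc2)c(OC)c1 | intermediate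
10 | methyl (5S)-5-[3,4-bis(benzyloxy)-5-methoxyphenyl]-5-hydroxy-3-oxopentanoate | COC(=O)CC(=O)C[C@H](O)c1cc(OCc2ccccc2)c(OCc2ccccc2)c(OC)c1 | intermediate
11 | methyl (5S)-5-[3,4-bis(benzyloxy)-5-methoxyphenyl]-2-{3-[4-(benzyloxy)-3-methoxyphenyl]propylidene}-5-hydroxy-3-oxopentanoate (E/Z mixture) | COC(=O)C(=CCCc1ccc(OCc2ccccc2)c(OC)c1)C(=O)C[C@H](O)c1cc(OCc2ccccc2)c(OCc2ccccc2)c(OC)c1 | intermediate
12 | methyl (2S,6S)-6-[3,4-bis(benzyloxy)-5-methoxyphenyl]-2-{2-[4-(benzyloxy)-3-methoxyphenyl]ethyl}-4-hydroxy-5,6-dihydro-2H-pyran-3-carboxylate | COc1cc(CC[C@H]2C(C(=O)OC)=C(O)C[C@@H](c3cc(OCc4ccccc4)c(OCc4ccccc4)c(OC)c3)O2)ccc1OCc1ccccc1 | intermediate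
13 | (2S,6S)-2-[3,4-bis(benzyloxy)-5-methoxyphenyl]-6-{2-[4-(benzyloxy)-3-methoxyphenyl]ethyl}oxan-4-one | COc1cc(CC[C@H]2CC(=O)C[C@@H](c3cc(OCc4ccccc4)c(OCc4ccccc4)c(OC)c3)O2)ccc1OCc1ccccc1 | intermediate
14 | (2S,4S,6S)-2-[3,4-bis(benzyloxy)-5-methoxyphenyl]-6-{2-[4-(benzyloxy)-3-methoxyphenyl]ethyl}oxan-4-ol | COc1cc(CC[C@H]2C[C@H](O)C[C@@H](c3cc(OCc4ccccc4)c(OCc4ccccc4)c(OC)c3)O2)ccc1OCc1ccccc1 | intermediate
15 | (2S,4S,6S)-2-[3,4-bis(benzyloxy)-5-methoxyphenyl]-6-{2-[4-(benzyloxy)-3-methoxyphenyl]ethyl}oxan-4-yl acetate | COc1cc(CC[C@H]2C[C@H](OC(C)=O)C[C@@H](c3cc(OCc4ccccc4)c(OCc4ccccc4)c(OC)c3)O2)ccc1OCc1ccccc1 | intermediate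
16 | (2S,4S,6S)-2-(3,4-dihydroxy-5-methoxyphenyl)-6-[2-(4-hydroxy-3-methoxyphenyl)ethyl]oxan-4-yl acetate | COc1cc(CC[C@H]2C[C@H](OC(C)=O)C[C@@H](c3cc(O)c(O)c(OC)c3)O2)ccc1O | target

## Step count and risks

Total step count: 10. Longest linear sequence: 7 steps (3 → 4 → 5 → 12 → 13 → 14 → 15 → 16; the branch from 6 through 7 and 8 is equally long).

**Step 6 (key step).** Three things may go wrong.

- Enantioselectivity may be low, because the electron-rich aldehyde 2 is a sluggish electrophile and uncatalysed background addition could compete.
- The benzylic carbinol of 10 may ionise or dehydrate in CF3CO2H before ring closure.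
- The enolisable aldehyde 5 may self-condense under acid and so escape the Knoevenagel step.

The fallback exchanges the roles of the two aldehydes and sets out from 5, 8 and 2. Addition of 8 to the aliphatic aldehyde 5 under Ti(OiPr)4 and (R)-BINOL would give methyl (5S)-7-[4-(benzyloxy)-3-methoxyphenyl]-3,5-bis(trimethylsilyloxy)hept-2-enoate F1. The antipodal ligand is needed because C2 and C6 of the cis ring have mirror-image local arrangements. CF3CO2H would release methyl (5S)-7-[4-(benzyloxy)-3-methoxyphenyl]-5-hydroxy-3-oxoheptanoate F2. Knoevenagel condensation with the non-enolisable aldehyde 2 would give methyl (5S)-2-{[3,4-bis(benzyloxy)-5-methoxyphenyl]methylidene}-7-[4-(benzyloxy)-3-methoxyphenyl]-5-hydroxy-3-oxoheptanoate F3. Oxa-Michael closure, now forming O1–C6 under thermodynamic control, would give the regioisomeric ester methyl (2R,6S)-2-[3,4-bis(benzyloxy)-5-methoxyphenyl]-6-{2-[4-(benzyloxy)-3-methoxyphenyl]ethyl}-4-hydroxy-5,6-dihydro-2H-pyran-3-carboxylate F4. Decarboxylation under the conditions of step 7 removes the regiochemical difference, and the sequence rejoins the route at 13. In this variant the benzylic C–O bond is never present as a free carbinol in acid.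

**Step 7.** At 160 °C the product ketone 13 no longer has a stabilised enol. It may open by β-elimination toward C6 and lose water to a cross-conjugated dienone, or hydrolysis may stall. The fallback sets out from 12 and changes the way the ester is removed. DMAP-catalysed transesterification with allyl alcohol in refluxing toluene, a neutral exchange that proceeds while the β-dicarbonyl is still protected as its enol, would give prop-2-en-1-yl (2S,6S)-6-[3,4-bis(benzyloxy)-5-methoxyphenyl]-2-{2-[4-(benzyloxy)-3-methoxyphenyl]ethyl}-4-hydroxy-5,6-dihydro-2H-pyran-3-carboxylate F5. Allyl transfer to morpholine with Pd(PPh3)4 (zerovalent palladium) in THF at room temperature would then release the β-keto acid, which loses CO2 at once. The sequence rejoins the route at 13 without the ketone ever being heated.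

**Step 10.** Over-reduction may cleave the benzylic C6–O1 bond, opening the ring, once the para-hydroxyl is free; the catechol may also oxidise during isolation. The fallback sets out from 15 and replaces reductive cleavage by Lewis-acid debenzylation. BCl3 with pentamethylbenzene as a non-basic benzyl-cation scavenger in CH2Cl2 at −78 °C should remove the three aryl benzyl ethers and spare the acetate. It leads directly to 16 and makes no new intermediate.

**Step 8.** Facial selectivity may be incomplete, or the basic hydride may enolise the ketone and induce β-elimination. The fallback sets out from 13 and reaches the axial oxygen by inversion. NaBH4 in methanol at 0 °C would give the equatorial alcohol (2S,4R,6S)-2-[3,4-bis(benzyloxy)-5-methoxyphenyl]-6-{2-[4-(benzyloxy)-3-methoxyphenyl]ethyl}oxan-4-ol F6 by axial attack of the small hydride. A Mitsunobu reaction with acetic acid (PPh3, diisopropyl azodicarboxylate, THF) would install the acetate with inversion at C4. The sequence rejoins the route at 15, and step 9 is no longer needed.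

## Further compounds

F1 | step 6 | methyl (5S)-7-[4-(benzyloxy)-3-methoxyphenyl]-3,5-bis(trimethylsilyloxy)hept-2-enoate | COC(=O)C=C(O[Si](C)(C)C)C[C@@H](O[Si](C)(C)C)CCc1ccc(OCc2ccccc2)c(OC)c1
F2 | step 6 | methyl (5S)-7-[4-(benzyloxy)-3-methoxyphenyl]-5-hydroxy-3-oxoheptanoate | COC(=O)CC(=O)C[C@@H](O)CCc1ccc(OCc2ccccc2)c(OC)c1
F3 | step 6 | methyl (5S)-2-{[3,4-bis(benzyloxy)-5-methoxyphenyl]methylidene}-7-[4-(benzyloxy)-3-methoxyphenyl]-5-hydroxy-3-oxoheptanoate | COC(=O)C(=Cc1cc(OCc2ccccc2)c(OCc2ccccc2)c(OC)c1)C(=O)C[C@@H](O)CCc1ccc(OCc2ccccc2)c(OC)c1
F4 | step 6 | methyl (2R,6S)-2-[3,4-bis(benzyloxy)-5-methoxyphenyl]-6-{2-[4-(benzyloxy)-3-methoxyphenyl]ethyl}-4-hydroxy-5,6-dihydro-2H-pyran-3-carboxylate | COc1cc(CC[C@H]2CC(O)=C(C(=O)OC)[C@@H](c3cc(OCc4ccccc4)c(OCc4ccccc4)c(OC)c3)O2)ccc1OCc1ccccc1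
F5 | step 7 | prop-2-en-1-yl (2S,6S)-6-[3,4-bis(benzyloxy)-5-methoxyphenyl]-2-{2-[4-(benzyloxy)-3-methoxyphenyl]ethyl}-4-hydroxy-5,6-dihydro-2H-pyran-3-carboxylate | COc1cc(CC[C@H]2C(C(=O)OCC=C)=C(O)C[C@@H](c3cc(OCc4ccccc4)c(OCc4ccccc4)c(OC)c3)O2)ccc1OCc1ccccc1
F6 | step 8 | (2S,4R,6S)-2-[3,4-bis(benzyloxy)-5-methoxyphenyl]-6-{2-[4-(benzyloxy)-3-methoxyphenyl]ethyl}oxan-4-ol | COc1cc(CC[C@H]2C[C@@H](O)C[C@@H](c3cc(OCc4ccccc4)c(OCc4ccccc4)c(OC)c3)O2)ccc1OCc1ccccc1
F0 | step 10 | none | none
A1 | alternative 1 | 1-[3,4-bis(benzyloxy)-5-methoxyphenyl]-2-{2-[(2S)-4-[4-(benzyloxy)-3-methoxyphenyl]-2-[(tert-butyldimethylsilyl)oxy]butyl]-1,3-dithian-2-yl}ethan-1-ol (both carbinol epimers) | COc1cc(CC[C@H](O[Si](C)(C)C(C)(C)C)CC2(CC(O)c3cc(OCc4ccccc4)c(OCc4ccccc4)c(OC)c3)SCCCS2)ccc1OCc1ccccc1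
A2 | alternative 1 | (2S)-2-{2-[4-(benzyloxy)-3-methoxyphenyl]ethyl}oxirane | COc1cc(CC[C@H]2CO2)ccc1OCc1ccccc1
A3 | alternative 1 | 2-[3,4-bis(benzyloxy)-5-methoxyphenyl]oxirane (racemic) | COc1cc(C2CO2)cc(OCc2ccccc2)c1OCc1ccccc1
A4 | alternative 1 | 2-(tert-butyldimethylsilyl)-1,3-dithiane | CC(C)(C)[Si](C)(C)C1SCCCS1
A5 | alternative 2 | 1-[4-(benzyloxy)-3-methoxyphenyl]-2-[(2R,4S,6S)-6-[3,4-bis(benzyloxy)-5-methoxyphenyl]-4-[(tert-butyldimethylsilyl)oxy]oxan-2-yl]ethan-1-one | COc1cc(C(=O)C[C@H]2C[C@H](O[Si](C)(C)C(C)(C)C)C[C@@H](c3cc(OCc4ccccc4)c(OCc4ccccc4)c(OC)c3)O2)ccc1OCc1ccccc1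
A6 | alternative 2 | (1S,3S)-1-[3,4-bis(benzyloxy)-5-methoxyphenyl]-3-[(tert-butyldimethylsilyl)oxy]hex-5-en-1-ol | C=CC[C@H](O[Si](C)(C)C(C)(C)C)C[C@H](O)c1cc(OCc2ccccc2)c(OCc2ccccc2)c(OC)c1
A7 | alternative 2 | 1-[4-(benzyloxy)-3-methoxyphenyl]prop-2-en-1-one | C=CC(=O)c1ccc(OCc2ccccc2)c(OC)c1
A8 | alternative 3 | (2S,4S,6S)-2-[3-(benzyloxy)-4-hydroxy-5-methoxyphenyl]-6-{2-[4-(benzyloxy)-3-methoxyphenyl]ethyl}oxan-4-ol | COc1cc(CC[C@H]2C[C@H](O)C[C@@H](c3cc(OC)c(O)c(OCc4ccccc4)c3)O2)ccc1OCc1ccccc1
A9 | alternative 3 | (3R,5S)-1-[3-(benzyloxy)-4-hydroxy-5-methoxyphenyl]-7-[4-(benzyloxy)-3-methoxyphenyl]heptane-3,5-diol | COc1cc(CC[C@H](O)C[C@H](O)CCc2cc(OC)c(O)c(OCc3ccccc3)c2)ccc1OCc1ccccc1
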